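**Plan**

- Cuts: first the hydride-level changes (C9' ester, three O-pivalates), then C7'–C8' and C8–C9 of the tetrahydrofuran together (retro-(3+2)), then C7'–O of the ylide precursor and C7–C8 of the enoate (aryl aldehyde plus propiolate).
- Feature: ring atoms C7'–O–C9 are the C–O–C unit of a carbonyl ylide, ArCH=O(+)–CH2(−); C8'=C8, carrying cis C9' (ester level) and the C7 aryl carbinol, is a (Z)-γ-acyloxy enoate.
- Forward: vanillin pivalate gives (a) an α-chloro (trimethylsilyl)methyl ether and (b), by alkynylation, O-pivaloylation and semihydrogenation, the enoate; CsF joins the two and closes the only ring; LiAlH4 unmasks the target.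
- Stereochemistry: C7 from ligand-controlled alkynylation; C8 and C8' from the Z geometry (cis) plus facial control by C7 under allylic 1,3-strain; C7' from the exo approach of the ylide.

Key step: step 6

Remark on numbering: ring O–C7'–C8'–C8–C9; C7 is the carbinol carbon on C8 and C9' the CH2OH carbon on C8'; Ar = 3-methoxy-4-(pivaloyloxy)phenyl.

Assumption: (R,R)-ProPhenol is taken as the ligand enantiomer that sends the alkynylzinc to the Re face of the aryl aldehyde; if the sense is the opposite, (S,S)-ProPhenol is used in step 3 and nothing else changes.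

**Route**

Step 1
Reactants: 1 vanillin; 2 pivaloyl chloride
Product: 3 4-formyl-2-methoxyphenyl pivalate
Conditions: Et3N, DMAP (cat.), CH2Cl2, 0 °C to rt
Reagents that add atoms: none
Why: DMAP-catalysed O-acylation (nucleophilic acyl substitution) masks the phenol as a hindered, electron-withdrawing ester that should tolerate HCl, Me2Zn and fluoride and fall to LiAlH4 at the end; no stereocentre is formed.

Step 2
Reactants: 3 4-formyl-2-methoxyphenyl pivalate; 4 (trimethylsilyl)methanol
Product: 6 chloro[3-methoxy-4-(pivaloyloxy)phenyl]methyl (trimethylsilyl)methyl ether (racemic), via hemiacetal 5 (not isolated)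
Conditions: HCl (g), MgSO4, CH2Cl2, −10 to 0 °C; filtered and concentrated under N2, used at once in step 6
Reagents that add atoms: hydrogen chloride, Cl
Why: Classical α-chloro ether synthesis (hemiacetal 5 from aldehyde and alcohol, then replacement of its hydroxyl by chloride under HCl) should work because the acyloxy-substituted arene is not electron-rich enough to make the benzylic chloride unmanageably labile, and the new centre is racemic and irrelevant since it disappears in the ylide.

Step 3
Reactants: 3 4-formyl-2-methoxyphenyl pivalate; 7 methyl propiolate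
Product: 9 methyl (4S)-4-hydroxy-4-[3-methoxy-4-(pivaloyloxy)phenyl]but-2-ynoate, via alkynylzinc species 8 (not isolated)
Conditions: Me2Zn (3 equiv), (R,R)-ProPhenol (10 mol %), PhMe, 0 to 4 °C; aq. NH4Cl
Reagents that add atoms: none
Why: In this catalytic asymmetric alkynylation of an aldehyde the alkynylzinc 8 is delivered within the chiral dinuclear zinc–ProPhenol pocket to the Re face of the aryl aldehyde, which sets C7 as S (CIP: alkynyl above aryl), the spatial arrangement that reads as 7R once the alkyne is reduced.

Step 4
Reactants: 9 methyl (4S)-4-hydroxy-4-[3-methoxy-4-(pivaloyloxy)phenyl]but-2-ynoate; 2 pivaloyl chloride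
Product: 10 methyl (4S)-4-[3-methoxy-4-(pivaloyloxy)phenyl]-4-(pivaloyloxy)but-2-ynoate
Conditions: pyridine, DMAP (cat.), CH2Cl2, 0 °C to rt
Reagents that add atoms: none
Why: DMAP-catalysed acylation under weakly basic conditions caps the propargylic alcohol before base-induced isomerisation to the γ-keto enoate can set in, leaves the C7–O bond untouched, and prevents butenolide formation once the alkyne has been reduced.

Step 5
Reactants: 10 methyl (4S)-4-[3-methoxy-4-(pivaloyloxy)phenyl]-4-(pivaloyloxy)but-2-ynoate
Product: 11 methyl (2Z,4R)-4-[3-methoxy-4-(pivaloyloxy)phenyl]-4-(pivaloyloxy)but-2-enoate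
Conditions: H2 (1 atm), Pd/CaCO3 poisoned with Pb(OAc)2, quinoline, EtOAc, rt, stopped after one equivalent
Reagents that add atoms: none
Why: Lindlar semihydrogenation adds H2 syn on the poisoned palladium surface and should stop at the (Z)-alkene, while C7 is not touched and changes its descriptor from S to R only because the alkenyl arm now ranks below the aryl group.

Step 6
Reactants: 6 chloro[3-methoxy-4-(pivaloyloxy)phenyl]methyl (trimethylsilyl)methyl ether; 11 methyl (2Z,4R)-4-[3-methoxy-4-(pivaloyloxy)phenyl]-4-(pivaloyloxy)but-2-enoate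
Product: 13 methyl (2S,3S,4R)-2-[3-methoxy-4-(pivaloyloxy)phenyl]-4-{(R)-[3-methoxy-4-(pivaloyloxy)phenyl](pivaloyloxy)methyl}tetrahydrofuran-3-carboxylate, via carbonyl ylide 12 (not isolated)
Conditions: 6 (2–3 equiv, slow addition), CsF (dried), MeCN, rt
Reagents that add atoms: none
Why: Fluoride attacks silicon of 6 and chloride leaves from the acetal carbon (1,3-elimination) to give the non-stabilised carbonyl ylide 12, which adds across the enoate C=C in a concerted suprafacial (3+2) dipolar cycloaddition; the closest known reaction type is the CsF-triggered addition of carbonyl ylides from α-chloroalkyl silylmethyl ethers to acrylates, fumarates and maleates. The tetrahydrofuran closes in this single event by union of the three-atom C7'–O–C9 dipole with C8'=C8 (bonds C7'–C8' and C9–C8), not by a separate cyclisation. C8 and C8' follow from the Z geometry, which keeps the ester and the C7 arm cis, and from the face chosen by C7: allylic 1,3-strain with the cis ester holds H7 in the alkene plane, the aryl and pivaloyloxy groups flank the two faces, and the dipole should enter anti to the aryl group, whose two ortho positions make it the more demanding neighbour for the incoming CH2 terminus, whereas the planar ester on oxygen can turn away. C7' follows from an exo transition state of the E-configured ylide (ylide oxygen on the side of the two alkene hydrogens), which places the new aryl group trans to the ester. Three selectivities are needed: regiochemistry (the unhindered, more nucleophilic CH2 terminus to the β-carbon C8, which also keeps the bulky ArCH terminus away from the branched C7), exo approach, and attack anti to the C7 aryl group; the first two rest on sterics and polarity, while the third competes with the stereoelectronic preference for a C–O bond anti to the incoming carbon and is the least secure point.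

Step 7
Reactants: 13 methyl (2S,3S,4R)-2-[3-methoxy-4-(pivaloyloxy)phenyl]-4-{(R)-[3-methoxy-4-(pivaloyloxy)phenyl](pivaloyloxy)methyl}tetrahydrofuran-3-carboxylate
Product: 14 target
Conditions: LiAlH4 (excess), THF, 0 °C to rt; aq. KNaC4H4O6 work-up near neutral pH
Reagents that add atoms: none
Why: Hydride reduction with LiAlH4 converts the methyl ester into the C9' primary alcohol and cleaves all three pivalates by attack at the acyl carbons, so no bond at a stereocentre is broken (C8' becomes R by CIP ranking only), and the non-acidic work-up avoids ring closure of the C7 carbinol onto C9'–OH.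

**Compound list**

1 | vanillin | COc1cc(C=O)ccc1O | starting material
2 | pivaloyl chloride | CC(C)(C)C(=O)Cl | starting material
3 | 4-formyl-2-methoxyphenyl pivalate | COc1cc(C=O)ccc1OC(=O)C(C)(C)C | intermediate
4 | (trimethylsilyl)methanol | C[Si](C)(C)CO | starting material
5 | hydroxy[3-methoxy-4-(pivaloyloxy)phenyl]methyl (trimethylsilyl)methyl ether (hemiacetal, not isolated) | COc1cc(C(O)OC[Si](C)(C)C)ccc1OC(=O)C(C)(C)C | intermediate
6 | chloro[3-methoxy-4-(pivaloyloxy)phenyl]methyl (trimethylsilyl)methyl ether, racemic | COc1cc(C(Cl)OC[Si](C)(C)C)ccc1OC(=O)C(C)(C)C | intermediate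
7 | methyl propiolate | C#CC(=O)OC | starting material
8 | methyl 3-(methylzincio)prop-2-ynoate (not isolated) | COC(=O)C#C[Zn]C | intermediate
9 | methyl (4S)-4-hydroxy-4-[3-methoxy-4-(pivaloyloxy)phenyl]but-2-ynoate | COC(=O)C#C[C@@H](O)c1ccc(OC(=O)C(C)(C)C)c(OC)c1 | intermediate
10 | methyl (4S)-4-[3-methoxy-4-(pivaloyloxy)phenyl]-4-(pivaloyloxy)but-2-ynoate | COC(=O)C#C[C@@H](OC(=O)C(C)(C)C)c1ccc(OC(=O)C(C)(C)C)c(OC)c1 | intermediate
11 | methyl (2Z,4R)-4-[3-methoxy-4-(pivaloyloxy)phenyl]-4-(pivaloyloxy)but-2-enoate | COC(=O)/C=C\[C@@H](OC(=O)C(C)(C)C)c1ccc(OC(=O)C(C)(C)C)c(OC)c1 | intermediate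
12 | (E)-carbonyl ylide ArCH=O(+)–CH2(−), Ar = 3-methoxy-4-(pivaloyloxy)phenyl (not isolated) | [CH2-]/[O+]=C/c1ccc(OC(=O)C(C)(C)C)c(OC)c1 | intermediate
13 | methyl (2S,3S,4R)-2-[3-methoxy-4-(pivaloyloxy)phenyl]-4-{(R)-[3-methoxy-4-(pivaloyloxy)phenyl](pivaloyloxy)methyl}tetrahydrofuran-3-carboxylate | COc1cc([C@H]2OC[C@H]([C@@H](OC(=O)C(C)(C)C)c3ccc(OC(=O)C(C)(C)C)c(OC)c3)[C@@H]2C(=O)OC)ccc1OC(=O)C(C)(C)C | intermediate
14 | 4-[(2S,3R,4R)-4-[(R)-hydroxy(4-hydroxy-3-methoxyphenyl)methyl]-3-(hydroxymethyl)oxolan-2-yl]-2-methoxyphenol | COc1cc([C@H]2OC[C@H]([C@@H](O)c3ccc(O)c(OC)c3)[C@@H]2CO)ccc1O | target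

**Count**

Total steps: 7. Longest linear sequence: 6 steps (1 → 3 → 9 → 10 → 11 → 13 → 14); the ylide precursor 6 is a two-step branch from 1.

**Steps most likely to fail**

Step 6. The facial selectivity may be low or reversed, because the ylide may prefer the face anti to the C7–O bond instead of the face anti to the C7 aryl group. Loss of regio- or exo-selectivity and fluoride-induced γ-deprotonation with Z/E isomerisation are lesser concerns. The fallback accepts attack anti to oxygen, makes it dominant, and then inverts C7. It sets out from aldehyde 3. Alkynylation with tert-butyl propiolate under the enantiomeric ligand, (S,S)-ProPhenol/Me2Zn, should give tert-butyl (4R)-4-hydroxy-4-[3-methoxy-4-(pivaloyloxy)phenyl]but-2-ynoate F1. Silylation (TIPSOTf, 2,6-lutidine, CH2Cl2) should give the triisopropylsilyl ether F2, and semihydrogenation as in step 5 the (2Z,4S)-enoate F3. With a bulky silyloxy group the steric and the stereoelectronic preference point the same way, so the ylide from 6 (CsF, MeCN) should add anti to oxygen and give the cycloadduct F4, which has the ring centres of the target and the epimeric configuration at C7. Desilylation (Bu4NF/AcOH, THF) should give the C7 alcohol F5, which the tert-butyl ester keeps from lactonising. A Mitsunobu reaction (PhCO2H, PPh3, DIAD, THF, 0 °C) should invert C7 and give the (7R)-benzoate F6. LiAlH4 then reduces the tert-butyl ester and cleaves the benzoate and both aryl pivalates, so the fallback returns to the route at the target 14.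

Step 2. The chloro ether may not form cleanly, because the water set free drives the equilibrium back to hemiacetal and aldehyde, and the product may hydrolyse on handling. The fallback separates C–O bond formation from chloride introduction. It sets out from 3 and 4. Acid-catalysed acetalisation with two equivalents of 4 (TsOH, cyclohexane, water separator) should give the stable, purifiable bis[(trimethylsilyl)methyl] acetal F7. Acetyl chloride with a trace of ZnCl2 under anhydrous conditions should then exchange one alkoxy group for chloride, with (trimethylsilyl)methyl acetate as the coproduct, and the fallback returns to the route at 6.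

Step 3. Enantioselectivity may be insufficient, turnover may be slow, or methyl transfer from Me2Zn may compete. The fallback replaces catalytic asymmetric addition by a racemic addition and an enzymatic resolution. It sets out from 3 and 7. Deprotonation of 7 with LiN(SiMe3)2 in THF at −78 °C and addition to 3 should give the racemic alkynol F8. Lipase-catalysed acetylation (Pseudomonas cepacia lipase, vinyl acetate, tBuOMe) should, with the aryl group as the large and the linear alkynoate arm as the medium substituent in the usual empirical model, acetylate the (S)-enantiomer to the (4S)-acetate F9, which is separated from the unreacted (R)-alcohol. Hydrolysis of F9 with the same lipase in pH 7 phosphate buffer returns to the route at 9.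

**Further compounds**

F1 | step 6 | tert-butyl (4R)-4-hydroxy-4-[3-methoxy-4-(pivaloyloxy)phenyl]but-2-ynoate | CC(C)(C)OC(=O)C#C[C@H](O)c1ccc(OC(=O)C(C)(C)C)c(OC)c1
F2 | step 6 | tert-butyl (4R)-4-[3-methoxy-4-(pivaloyloxy)phenyl]-4-[(triisopropylsilyl)oxy]but-2-ynoate | CC(C)(C)OC(=O)C#C[C@H](O[Si](C(C)C)(C(C)C)C(C)C)c1ccc(OC(=O)C(C)(C)C)c(OC)c1
F3 | step 6 | tert-butyl (2Z,4S)-4-[3-methoxy-4-(pivaloyloxy)phenyl]-4-[(triisopropylsilyl)oxy]but-2-enoate | CC(C)(C)OC(=O)/C=C\[C@H](O[Si](C(C)C)(C(C)C)C(C)C)c1ccc(OC(=O)C(C)(C)C)c(OC)c1
F4 | step 6 | tert-butyl (2S,3S,4R)-2-[3-methoxy-4-(pivaloyloxy)phenyl]-4-{(S)-[3-methoxy-4-(pivaloyloxy)phenyl][(triisopropylsilyl)oxy]methyl}tetrahydrofuran-3-carboxylate | COc1cc([C@H]2OC[C@H]([C@H](O[Si](C(C)C)(C(C)C)C(C)C)c3ccc(OC(=O)C(C)(C)C)c(OC)c3)[C@@H]2C(=O)OC(C)(C)C)ccc1OC(=O)C(C)(C)C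
F5 | step 6 | tert-butyl (2S,3S,4R)-4-{(S)-hydroxy[3-methoxy-4-(pivaloyloxy)phenyl]methyl}-2-[3-methoxy-4-(pivaloyloxy)phenyl]tetrahydrofuran-3-carboxylate | COc1cc([C@H]2OC[C@H]([C@H](O)c3ccc(OC(=O)C(C)(C)C)c(OC)c3)[C@@H]2C(=O)OC(C)(C)C)ccc1OC(=O)C(C)(C)C
F6 | step 6 | tert-butyl (2S,3S,4R)-4-{(R)-(benzoyloxy)[3-methoxy-4-(pivaloyloxy)phenyl]methyl}-2-[3-methoxy-4-(pivaloyloxy)phenyl]tetrahydrofuran-3-carboxylate | COc1cc([C@H]2OC[C@H]([C@@H](OC(=O)c4ccccc4)c3ccc(OC(=O)C(C)(C)C)c(OC)c3)[C@@H]2C(=O)OC(C)(C)C)ccc1OC(=O)C(C)(C)C
F7 | step 2 | 4-{bis[(trimethylsilyl)methoxy]methyl}-2-methoxyphenyl pivalate | COc1cc(C(OC[Si](C)(C)C)OC[Si](C)(C)C)ccc1OC(=O)C(C)(C)C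
F8 | step 3 | methyl 4-hydroxy-4-[3-methoxy-4-(pivaloyloxy)phenyl]but-2-ynoate, racemic | COC(=O)C#CC(O)c1ccc(OC(=O)C(C)(C)C)c(OC)c1
F9 | step 3 | methyl (4S)-4-acetoxy-4-[3-methoxy-4-(pivaloyloxy)phenyl]but-2-ynoate | COC(=O)C#C[C@@H](OC(C)=O)c1ccc(OC(=O)C(C)(C)C)c(OC)c1
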